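**Retrosynthetic overview**
- The target is the (2S)-flavanone (2S by CIP analysis of the given SMILES). It comes from its 5,7-bis-MOM ether by acetal removal, and that from an allyl 3-carboxylate by deallylation and decarboxylation.
- Ring C, the only ring made, is closed by a catalyst-controlled enantioselective intramolecular oxa-Michael addition of one free phenol onto an alkylidene β-ketoester. This sets C2.
- Key C–C bond: Knoevenagel-type intermolecular aldol condensation of the ring A β-ketoester with veratraldehyde (ring B). The β-ketoester comes from the ring A methyl ketone by crossed Claisen condensation with diallyl carbonate.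
- Ring A: phloroglucinol is differentiated as one TIPS ether and two MOM ethers. Two directed ortho-lithiations place geranyl between the MOM ethers and acetyl next to the oxygen that becomes O1, which fixes the 6-geranyl pattern.
- Rings A and B are bought aromatic; ring C is formed in step 10.

Abbreviations: geranyl = (2E)-3,7-dimethylocta-2,6-dien-1-yl; MOM = methoxymethyl; THP = oxan-2-yl; TIPS = tri(propan-2-yl)silyl.

Assumption: the epi-aminoquinidine-derived thiourea is taken to give the 2S product; this is checked on the first run by chiral HPLC and CD, and the quinine-derived pseudo-enantiomer is the drop-in replacement if the sense is reversed.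

**Step 1**
Reactants: 1 phloroglucinol (benzene-1,3,5-triol)
Product: 2 5-(TIPS-oxy)benzene-1,3-diol
Conditions: TIPSCl (1.0 equiv), imidazole (1.5 equiv), 1 in excess (3 equiv, recovered by aqueous extraction), DMF, 0 °C to rt
Reagents that add atoms: chlorotri(propan-2-yl)silane (TIPSCl), CC(C)[Si](Cl)(C(C)C)C(C)C
Why: Statistical mono-silylation of three equivalent phenols, favoured by excess cheap triol, installs a bulky silyl ether that later blocks lithiation at its ortho positions and marks the oxygen that becomes O1.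

**Step 2**
Reactants: 2 5-(TIPS-oxy)benzene-1,3-diol
Product: 3 [3,5-bis(methoxymethoxy)phenoxy]tri(propan-2-yl)silane
Conditions: MOMCl (2.5 equiv), i-Pr2NEt (3 equiv), CH2Cl2, 0 °C to rt
Reagents that add atoms: chloromethyl methyl ether (MOMCl), COCCl
Why: Amine-mediated O-alkylation (methoxymethylation) of the two remaining phenols gives the two acetal directing groups without disturbing the aryl silyl ether.

**Step 3**
Reactants: 3 [3,5-bis(methoxymethoxy)phenoxy]tri(propan-2-yl)silane; 4 geranyl bromide ((2E)-1-bromo-3,7-dimethylocta-2,6-diene)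
Product: 6 [4-geranyl-3,5-bis(methoxymethoxy)phenoxy]tri(propan-2-yl)silane, via aryllithium 5 (not isolated)
Conditions: n-BuLi (1.1 equiv), THF, 0 °C, 1 h; CuBr·SMe2 (10 mol%), −78 °C; then 4 (1.2 equiv), −78 °C to rt
Reagents that add atoms: none
Why: Directed ortho-metalation occurs only at the carbon flanked by both MOM ethers because the TIPS ether shields its neighbours, and copper-catalysed SN2 allylic substitution on the primary bromide attaches geranyl with the E-alkene untouched.

**Step 4**
Reactants: 6 [4-geranyl-3,5-bis(methoxymethoxy)phenoxy]tri(propan-2-yl)silane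
Product: 7 4-geranyl-3,5-bis(methoxymethoxy)phenol
Conditions: Bu4NF (1.1 equiv), THF, 0 °C; aq NH4Cl
Reagents that add atoms: none
Why: Fluoride-driven desilylation frees only this phenol, since MOM ethers and alkenes are inert to Bu4NF.

**Step 5**
Reactants: 7 4-geranyl-3,5-bis(methoxymethoxy)phenol
Product: 8 2-[4-geranyl-3,5-bis(methoxymethoxy)phenoxy]oxane (racemic at the acetal carbon)
Conditions: 3,4-dihydro-2H-pyran (2 equiv), PPTS (5 mol%), CH2Cl2, rt
Reagents that add atoms: 3,4-dihydro-2H-pyran, C1=COCCC1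
Why: Acid-catalysed addition of the phenol to the enol ether (tetrahydropyranylation) gives an acetal that directs lithiation and can later be removed in the presence of the MOM ethers; its racemic centre is inconsequential.

**Step 6**
Reactants: 8 2-[4-geranyl-3,5-bis(methoxymethoxy)phenoxy]oxane; 9 N-methoxy-N-methylacetamide
Product: 11 1-[3-geranyl-2,4-bis(methoxymethoxy)-6-(oxan-2-yloxy)phenyl]ethan-1-one, via aryllithium 10 (not isolated)
Conditions: n-BuLi (1.2 equiv), TMEDA (1.2 equiv), THF, 0 °C, 1 h; then 9 (1.5 equiv), −78 °C to 0 °C; aq NH4Cl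
Reagents that add atoms: none
Why: A second directed ortho-metalation at one of the two equivalent ring CH positions (each flanked by OTHP and OMOM), followed by Weinreb ketone synthesis through a chelated adduct that cannot over-add, puts the acetyl group between the future O1 and the MOM-oxygen next to geranyl.

**Step 7**
Reactants: 11 1-[3-geranyl-2,4-bis(methoxymethoxy)-6-(oxan-2-yloxy)phenyl]ethan-1-one; 12 diallyl carbonate
Product: 13 prop-2-en-1-yl 3-[3-geranyl-2,4-bis(methoxymethoxy)-6-(oxan-2-yloxy)phenyl]-3-oxopropanoate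
Conditions: NaH (2.5 equiv), 12 (3 equiv), THF, reflux; aq NH4Cl
Reagents that add atoms: none
Why: Crossed Claisen condensation of the methyl ketone enolate with the non-enolisable carbonate is driven to completion by deprotonation of the β-ketoester product, and the acetals and alkenes are inert to NaH.

**Step 8**
Reactants: 13 prop-2-en-1-yl 3-[3-geranyl-2,4-bis(methoxymethoxy)-6-(oxan-2-yloxy)phenyl]-3-oxopropanoate; 14 veratraldehyde (3,4-dimethoxybenzaldehyde)
Product: 15 prop-2-en-1-yl 2-[3-geranyl-2,4-bis(methoxymethoxy)-6-(oxan-2-yloxy)benzoyl]-3-(3,4-dimethoxyphenyl)prop-2-enoate (E/Z mixture at the new alkene)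
Conditions: 14 (1.1 equiv), piperidine (0.2 equiv), AcOH (0.2 equiv), benzene, reflux, Dean–Stark
Reagents that add atoms: none
Why: Knoevenagel-type intermolecular aldol condensation of the active methylene with the non-enolisable aldehyde forms the key ring A–ring B carbon–carbon bond, while the THP ether prevents premature racemic ring closure.

**Step 9**
Reactants: 15 prop-2-en-1-yl 2-[3-geranyl-2,4-bis(methoxymethoxy)-6-(oxan-2-yloxy)benzoyl]-3-(3,4-dimethoxyphenyl)prop-2-enoate
Product: 16 prop-2-en-1-yl 2-[3-geranyl-6-hydroxy-2,4-bis(methoxymethoxy)benzoyl]-3-(3,4-dimethoxyphenyl)prop-2-enoate (E/Z mixture)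
Conditions: PPTS (0.2 equiv), MeOH–CH2Cl2, 0 °C to rt; used at once
Reagents that add atoms: none
Why: Mild transacetalisation to methanol cleaves the aryl THP acetal much faster than the MOM ethers, unveiling the only phenol that can cyclise while the weakly acidic medium keeps the uncatalysed oxa-Michael reaction slow.

**Step 10**
Reactants: 16 prop-2-en-1-yl 2-[3-geranyl-6-hydroxy-2,4-bis(methoxymethoxy)benzoyl]-3-(3,4-dimethoxyphenyl)prop-2-enoate
Product: 17 prop-2-en-1-yl (2S)-2-(3,4-dimethoxyphenyl)-6-geranyl-5,7-bis(methoxymethoxy)-4-oxo-3,4-dihydro-2H-1-benzopyran-3-carboxylate (C3 epimers and enol in equilibrium)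
Conditions: N-[3,5-bis(trifluoromethyl)phenyl]-N'-[(9R)-6'-methoxycinchonan-9-yl]thiourea (10 mol%), toluene, −25 °C, 24–48 h
Reagents that add atoms: none
Why: In this enantioselective intramolecular oxa-Michael addition the quinuclidine nitrogen activates the phenol and the thiourea hydrogen-bonds the β-ketoester, so oxygen adds to one face of the doubly activated alkene and sets C2 as S, and the ester activation makes closure fast at low temperature and effectively irreversible.

**Step 11**
Reactants: 17 prop-2-en-1-yl (2S)-2-(3,4-dimethoxyphenyl)-6-geranyl-5,7-bis(methoxymethoxy)-4-oxo-3,4-dihydro-2H-1-benzopyran-3-carboxylate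
Product: 19 (2S)-2-(3,4-dimethoxyphenyl)-6-geranyl-5,7-bis(methoxymethoxy)-2,3-dihydro-4H-1-benzopyran-4-one, via beta-keto acid 18 (not isolated)
Conditions: Pd(OAc)2 (5 mol%), PPh3 (20 mol%), HCO2H (2.5 equiv), Et3N (2.0 equiv), THF, rt; then recrystallisation (hexane–EtOAc) to raise ee
Reagents that add atoms: none
Why: Tsuji-type deallylation by zerovalent palladium with formate as hydride donor releases the β-keto acid, which decarboxylates at room temperature in a slightly acidic buffer that does not open the pyranone ring, so C2 keeps its configuration.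

**Step 12**
Reactants: 19 (2S)-2-(3,4-dimethoxyphenyl)-6-geranyl-5,7-bis(methoxymethoxy)-2,3-dihydro-4H-1-benzopyran-4-one
Product: 20 (2S)-2-(3,4-dimethoxyphenyl)-6-geranyl-5,7-dihydroxy-2,3-dihydro-4H-1-benzopyran-4-one (target, CNP0268555.1)
Conditions: 3 M aq HCl–MeOH (1:5), 35–40 °C, monitored and stopped at full conversion
Reagents that add atoms: none
Why: Acid-catalysed acetal methanolysis removes both MOM groups (the 5-OMOM first, assisted by the neighbouring carbonyl) under conditions mild enough to spare the aryl methyl ethers, the geranyl alkenes and the C2 stereocentre.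

**Compound list**
1 | phloroglucinol (benzene-1,3,5-triol) | Oc1cc(O)cc(O)c1 | starting material
2 | 5-(TIPS-oxy)benzene-1,3-diol | CC(C)[Si](Oc1cc(O)cc(O)c1)(C(C)C)C(C)C | intermediate
3 | [3,5-bis(methoxymethoxy)phenoxy]tri(propan-2-yl)silane | COCOc1cc(OCOC)cc(O[Si](C(C)C)(C(C)C)C(C)C)c1 | intermediate
4 | geranyl bromide, (2E)-1-bromo-3,7-dimethylocta-2,6-diene | BrC/C=C(\C)CCC=C(C)C | starting material
5 | [2,6-bis(methoxymethoxy)-4-(TIPS-oxy)phenyl]lithium | [Li]c1c(OCOC)cc(O[Si](C(C)C)(C(C)C)C(C)C)cc1OCOC | intermediate (not isolated)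
6 | [4-geranyl-3,5-bis(methoxymethoxy)phenoxy]tri(propan-2-yl)silane | COCOc1cc(O[Si](C(C)C)(C(C)C)C(C)C)cc(OCOC)c1C/C=C(\C)CCC=C(C)C | intermediate
7 | 4-geranyl-3,5-bis(methoxymethoxy)phenol | COCOc1cc(O)cc(OCOC)c1C/C=C(\C)CCC=C(C)C | intermediate
8 | 2-[4-geranyl-3,5-bis(methoxymethoxy)phenoxy]oxane, racemic at the acetal carbon | COCOc1cc(OC2CCCCO2)cc(OCOC)c1C/C=C(\C)CCC=C(C)C | intermediate
9 | N-methoxy-N-methylacetamide | CC(=O)N(C)OC | starting material
10 | [3-geranyl-2,4-bis(methoxymethoxy)-6-(oxan-2-yloxy)phenyl]lithium, racemic acetal | [Li]c1c(OC2CCCCO2)cc(OCOC)c(C/C=C(\C)CCC=C(C)C)c1OCOC | intermediate (not isolated)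
11 | 1-[3-geranyl-2,4-bis(methoxymethoxy)-6-(oxan-2-yloxy)phenyl]ethan-1-one, racemic acetal | CC(=O)c1c(OC2CCCCO2)cc(OCOC)c(C/C=C(\C)CCC=C(C)C)c1OCOC | intermediate
12 | diallyl carbonate, bis(prop-2-en-1-yl) carbonate | C=CCOC(=O)OCC=C | starting material
13 | prop-2-en-1-yl 3-[3-geranyl-2,4-bis(methoxymethoxy)-6-(oxan-2-yloxy)phenyl]-3-oxopropanoate, racemic acetal | C=CCOC(=O)CC(=O)c1c(OC2CCCCO2)cc(OCOC)c(C/C=C(\C)CCC=C(C)C)c1OCOC | intermediate
14 | veratraldehyde, 3,4-dimethoxybenzaldehyde | COc1ccc(C=O)cc1OC | starting material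
15 | prop-2-en-1-yl 2-[3-geranyl-2,4-bis(methoxymethoxy)-6-(oxan-2-yloxy)benzoyl]-3-(3,4-dimethoxyphenyl)prop-2-enoate, E/Z mixture at the new alkene, racemic acetal | C=CCOC(=O)C(=Cc1ccc(OC)c(OC)c1)C(=O)c1c(OC2CCCCO2)cc(OCOC)c(C/C=C(\C)CCC=C(C)C)c1OCOC | intermediate
16 | prop-2-en-1-yl 2-[3-geranyl-6-hydroxy-2,4-bis(methoxymethoxy)benzoyl]-3-(3,4-dimethoxyphenyl)prop-2-enoate, E/Z mixture at the new alkene | C=CCOC(=O)C(=Cc1ccc(OC)c(OC)c1)C(=O)c1c(O)cc(OCOC)c(C/C=C(\C)CCC=C(C)C)c1OCOC | intermediate
17 | prop-2-en-1-yl (2S)-2-(3,4-dimethoxyphenyl)-6-geranyl-5,7-bis(methoxymethoxy)-4-oxo-3,4-dihydro-2H-1-benzopyran-3-carboxylate, C3 not defined (epimers and enol equilibrate) | COc1ccc([C@@H]2C(C(=O)OCC=C)C(=O)c3c(cc(OCOC)c(C/C=C(\C)CCC=C(C)C)c3OCOC)O2)cc1OC | intermediate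
18 | (2S)-2-(3,4-dimethoxyphenyl)-6-geranyl-5,7-bis(methoxymethoxy)-4-oxo-3,4-dihydro-2H-1-benzopyran-3-carboxylic acid, C3 not defined | COc1ccc([C@@H]2C(C(=O)O)C(=O)c3c(cc(OCOC)c(C/C=C(\C)CCC=C(C)C)c3OCOC)O2)cc1OC | intermediate (not isolated)
19 | (2S)-2-(3,4-dimethoxyphenyl)-6-geranyl-5,7-bis(methoxymethoxy)-2,3-dihydro-4H-1-benzopyran-4-one | COc1ccc([C@@H]2CC(=O)c3c(cc(OCOC)c(C/C=C(\C)CCC=C(C)C)c3OCOC)O2)cc1OC | intermediate
20 | (2S)-2-(3,4-dimethoxyphenyl)-6-geranyl-5,7-dihydroxy-2,3-dihydro-4H-1-benzopyran-4-one | COc1ccc([C@@H]2CC(=O)c3c(cc(O)c(C/C=C(\C)CCC=C(C)C)c3O)O2)cc1OC | target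

**Step count and risks**
Total step count: 12. Longest linear sequence: 12 steps, from phloroglucinol 1 to target 20; the route is fully linear, with 4, 9, 12 and 14 bought.

The three steps most likely to fail:

Step 10 (together with the unmasking in step 9). The 6'-oxygenated, doubly activated phenol 16 may cyclise without the catalyst, or the ee may be modest. The fallback sets out from 11 and comes back at 19. PPTS in MeOH removes the THP group to give 1-[3-geranyl-6-hydroxy-2,4-bis(methoxymethoxy)phenyl]ethan-1-one F1. Claisen–Schmidt aldol condensation of this ketone with 14 (KOH, EtOH, rt) gives the (E)-2'-hydroxychalcone F2. NaOAc in refluxing EtOH closes it to the racemic bis-MOM flavanone F3. Kinetic resolution by asymmetric transfer hydrogenation ([RhCl(Cp*)((R,R)-TsDPEN)], HCO2H–Et3N, EtOAc, rt, stopped near 55% conversion) reduces the 2R enantiomer to the (2R,4R)-cis-flavan-4-ol F4 and leaves 19, separated by chromatography. The yield ceiling is 50% but the ee is high.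

Step 12. Protic acid may add the freed 5- or 7-phenol across the geranyl alkene (chroman formation) or slowly erode ee. The fallback sets out from 19 and comes back at 20. TMSOTf with 2,2'-bipyridyl in CH2Cl2 at 0 °C exchanges both aryl MOM ethers for silyl ethers under buffered, non-protic conditions, giving the 5,7-bis(trimethylsilyl) ether F5. Water at neutral pH in the work-up hydrolyses it to 20.

Step 6. The aryllithium may form incompletely because of competing deprotonation at the benzylic-allylic CH2 of geranyl, or it may enolise the Weinreb amide. The fallback sets out from 7 and comes back at 11, so the second lithiation is avoided. Phenoxide-directed ortho-formylation (MgCl2, Et3N, paraformaldehyde, MeCN, reflux) gives 3-geranyl-6-hydroxy-2,4-bis(methoxymethoxy)benzaldehyde F6. Tetrahydropyranylation (3,4-dihydro-2H-pyran, PPTS) gives the THP-protected aldehyde F7. MeMgBr in THF at 0 °C gives the secondary benzylic alcohol F8. Dess–Martin periodinane with NaHCO3 oxidises it to 11.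

**Further compounds**
F1 | step 10 | 1-[3-geranyl-6-hydroxy-2,4-bis(methoxymethoxy)phenyl]ethan-1-one | CC(=O)c1c(O)cc(OCOC)c(C/C=C(\C)CCC=C(C)C)c1OCOC
F2 | step 10 | (2E)-3-(3,4-dimethoxyphenyl)-1-[3-geranyl-6-hydroxy-2,4-bis(methoxymethoxy)phenyl]prop-2-en-1-one | COc1ccc(/C=C/C(=O)c2c(O)cc(OCOC)c(C/C=C(\C)CCC=C(C)C)c2OCOC)cc1OC
F3 | step 10 | rac-2-(3,4-dimethoxyphenyl)-6-geranyl-5,7-bis(methoxymethoxy)-2,3-dihydro-4H-1-benzopyran-4-one | COc1ccc(C2CC(=O)c3c(cc(OCOC)c(C/C=C(\C)CCC=C(C)C)c3OCOC)O2)cc1OC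
F4 | step 10 | (2R,4R)-2-(3,4-dimethoxyphenyl)-6-geranyl-5,7-bis(methoxymethoxy)-3,4-dihydro-2H-1-benzopyran-4-ol | COc1ccc([C@H]2C[C@@H](O)c3c(cc(OCOC)c(C/C=C(\C)CCC=C(C)C)c3OCOC)O2)cc1OC
F5 | step 12 | (2S)-2-(3,4-dimethoxyphenyl)-6-geranyl-5,7-bis(trimethylsilyloxy)-2,3-dihydro-4H-1-benzopyran-4-one | COc1ccc([C@@H]2CC(=O)c3c(cc(O[Si](C)(C)C)c(C/C=C(\C)CCC=C(C)C)c3O[Si](C)(C)C)O2)cc1OC
F6 | step 6 | 3-geranyl-6-hydroxy-2,4-bis(methoxymethoxy)benzaldehyde | O=Cc1c(O)cc(OCOC)c(C/C=C(\C)CCC=C(C)C)c1OCOC
F7 | step 6 | 3-geranyl-2,4-bis(methoxymethoxy)-6-(oxan-2-yloxy)benzaldehyde, racemic acetal | O=Cc1c(OC2CCCCO2)cc(OCOC)c(C/C=C(\C)CCC=C(C)C)c1OCOC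
F8 | step 6 | 1-[3-geranyl-2,4-bis(methoxymethoxy)-6-(oxan-2-yloxy)phenyl]ethan-1-ol, diastereomer mixture | CC(O)c1c(OC2CCCCO2)cc(OCOC)c(C/C=C(\C)CCC=C(C)C)c1OCOC
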